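Read in a minute, these flasks run for 6.0 d, and their equations, charges and questions stand first.

    starting material + single product → side product (k1 = 0.030 L mol⁻¹ min⁻¹, Ea1 = 83.0 kJ mol⁻¹)
    starting material + reagent → other mono adduct (k2 = 0.0038 L mol⁻¹ min⁻¹, Ea2 = 92.0 kJ mol⁻¹)
    reagent + single product → double product (k3 = 0.0034 L mol⁻¹ min⁻¹, Ea3 = 85.0 kJ mol⁻¹)
    reagent + other mono adduct → double product (k4 = 0.0091 L mol⁻¹ min⁻¹, Ea4 = 82.0 kJ mol⁻¹)
    starting material + reagent → single product (k5 = 0.0055 L mol⁻¹ min⁻¹, Ea5 = 75.0 kJ mol⁻¹)
    single product ⇌ isomer of the product (K6 = 0.38, k6 = 7.1 × 10⁻⁵ min⁻¹, Ea6 = 117 kJ mol⁻¹, ΔH6 = −9.00 kJ mol⁻¹)
    (constants at 80 °C)

in all of them: time 6.0 d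
- dusk: starting material 0.10 M (fed, over 4.0 d); reagent 1.10 equiv; temperature 80 °C; all else is in the flask from the start; the feed brings no volume worth counting
- noon: starting material 0.10 M (fed, over 4.0 d); reagent 1.10 equiv; the addition at 50 °C, then warmed to 80 °C; the feed brings no volume worth counting
- spring: starting material 0.10 M; reagent 1.10 equiv (fed, over 4.0 d); temperature 80 °C; all else is in the flask from the start; the feed brings no volume worth counting
- winter: starting material 0.10 M; reagent 1.10 equiv (in portions, 4, over 4.0 d); temperature 80 °C; first portion at the start, last at 4.0 d

* which flask leads in amount of double product, in percent of the starting material charged ("all alike" within 1.5 percentage points) (dusk / noon / spring / winter / all alike)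
* how much double product is there at the end, in percent of the starting material charged: dusk
* how much double product is there at the end, in percent of the starting material charged: noon
* how much double product is there at the end, in percent of the starting material charged: spring
* how much double product is there at the end, in percent of the starting material charged: winter

- percentages count the starting material that a species holds: one side product counts as two
- constants are those at 80 °C; use the activation energies and enthalpies for any other temperature

The reckoning here follows one molecule of starting material. Its meeting with reagent gives other mono adduct in 0.409 of cases, and that adduct's one step forward leads to double product. The remaining meetings give single product, which forks again: the odds for side product against double product are 8.82, a selectivity factor, times the ratio q = c(starting material)/c(reagent), and each side product spends a second molecule of starting material. Double product formed per starting material spent is the fork yield Y. The isomer of the product is set aside, since its step at 7.1 × 10⁻⁵ min⁻¹ is slower than the loss of single product to the full charge of starting material.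

Time enters as the clock number Θ 2.62, the printed value being noon's: k4 times the charged c(starting material) times the time spent hot, which counts the lifetimes of other mono adduct against reagent standing at that concentration. The first meeting runs at a similar constant, so a molecule is counted through two gates, each with chance Θ/(Θ+1), and the estimate is Y times that chance squared. In noon the cold addition is counted as nil. In dusk, spring and winter the mean arrival falls at half the addition time, which gives Θ = 5.24 for each.

One number therefore fails to separate those three, and q must be read as well. Counted from the charges at mid-addition, q is one over twice the equivalents in dusk, giving Y = 35.7%. With both whole charges counted as present in noon's hot phase, Y = 31.1%. With half the reagent in at mid-addition in spring and winter, Y = 28.5%. The estimates are 25.2% for dusk, 16.3% for noon, 20.1% for spring and 20.1% for winter, which puts dusk in the lead.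

The forecast named dusk on the ground that “Dusk keeps reagent in excess longest”, and gave 37%, 26%, 32% and 32% for dusk, noon, spring and winter, higher figures than these.

The simulation puts dusk in the lead, with 27.8%, 18.4%, 22.1% and 21.0% for dusk, noon, spring and winter. A neighbour of noon charged with 0.060 M of starting material keeps the equivalents, and so the q and Y of this reckoning, but its clock number falls from 2.62 to 1.57. The same reckoning then gives 11.6% for that neighbour, and after 6.00 d it holds 13.5% of double product.

(All constants are made up; the flask was simulated.)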